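**Assumptions.** (i) tert-Butyl 2-methylbut-3-en-2-yl carbonate is taken as purchasable; if not, it is one step from 2-methylbut-3-en-2-ol and Boc2O. (ii) The sense of induction of the chiral acid in step 5 cannot be predicted with confidence; (R)-TRIP is written, and (S)-TRIP is used instead if the first run gives the 2R flavan. The target's single stereocentre is C2 of the flavan, and the given SMILES corresponds to 2S.

## Retrosynthetic overview

1. Kazinol B ⇒ 7-hydroxyflavylium (2-aryl-1-benzopyrylium) ion paired with a chiral phosphate. The key step is an enantioselective dearomative double transfer hydrogenation of the pyrylium ring, which sets C2 in the last step.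
2. Flavylium ⇒ (E)-2-hydroxy retro-chalcone (photo E→Z isomerisation and cyclodehydration in situ) ⇒ 2,4-dihydroxybenzaldehyde + B-ring methyl ketone.
3. B-ring ketone ⇒ bis(tertiary) ether of 3',4'-dihydroxyacetophenone by a tandem propargyl/allyl aryl Claisen, which builds the chromene and the ortho-prenyl group in one operation.
4. Ring order: the B-ring pyran (chromene) is formed first; the flavan heterocycle is closed and reduced last; ring A comes intact from the aldehyde. No protecting groups are used.

## Route

**Step 1**
Reactants: 1, 1-(3,4-dihydroxyphenyl)ethan-1-one (3',4'-dihydroxyacetophenone); 2, 3-chloro-3-methylbut-1-yne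
Product: 3, 1-[3-hydroxy-4-(2-methylbut-3-yn-2-yloxy)phenyl]ethan-1-one
Conditions: K2CO3 (1.1 equiv), KI, CuI (2 mol%), acetone, 55 °C, N2
Reagents that add atoms: 3-chloro-3-methylbut-1-yne, CC(C)(Cl)C#C
Why: Cu-assisted propargylic etherification; with about one equivalent of weak base only the more acidic 4-OH (para to the acetyl) is ionised, so the tertiary propargyl ether forms at O-4, as in the usual selective 4-O-alkylation of 3,4-dihydroxyaryl carbonyl compounds.

**Step 2**
Reactants: 3; 4, tert-butyl 2-methylbut-3-en-2-yl carbonate
Product: 5, 1-[3-(2-methylbut-3-en-2-yloxy)-4-(2-methylbut-3-yn-2-yloxy)phenyl]ethan-1-one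
Conditions: Pd(PPh3)4 (3 mol%), THF, 0 °C → rt
Reagents that add atoms: tert-butyl 2-methylbut-3-en-2-yl carbonate, C=CC(C)(C)OC(=O)OC(C)(C)C
Why: Decarboxylative Tsuji–Trost O-allylation; at low temperature the phenoxide attacks the more substituted terminus of the 1,1-dimethylallyl-Pd complex, giving the tertiary (reverse-prenyl) aryl ether at the only free OH.

**Step 3**
Reactants: 5
Product: 6, 1-[8-hydroxy-2,2-dimethyl-7-(3-methylbut-2-en-1-yl)-2H-chromen-6-yl]ethan-1-one
Conditions: PhNEt2, 140 °C, 3 h
Reagents that add atoms: none
Why: Tandem aromatic Claisen rearrangements through dearomatised cyclohexadienones: the 1,1-dimethylallyl ether shifts [3,3] to its only free ortho carbon (C-2, also the site favoured by the meta acyl group) to give the linear prenyl group, while the propargyl ether shifts to C-5 and then closes the 2,2-dimethylchromene by 1,5-H shift and oxa-6π electrocyclisation; the basic solvent prevents acid cyclisation of the new o-prenylphenol.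

**Step 4**
Reactants: 6; 7, 2,4-dihydroxybenzaldehyde
Product: 8, (E)-3-(2,4-dihydroxyphenyl)-1-[8-hydroxy-2,2-dimethyl-7-(3-methylbut-2-en-1-yl)-2H-chromen-6-yl]prop-2-en-1-one
Conditions: 50% aq. KOH (10 equiv), EtOH, N2, dark, rt → 45 °C, 24–48 h; then AcOH to pH 5
Reagents that add atoms: 2,4-dihydroxybenzaldehyde, O=Cc1ccc(O)cc1O
Why: Claisen–Schmidt aldol condensation with E1cB dehydration gives the E-enone, which is stable in base as its phenoxide; no strong acid is used, so the o-prenylphenol and chromene survive, but the aldehyde is deactivated as its phenoxide, so excess base and long reaction time are needed and the yield will be modest.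

**Step 5 (key step)**
Reactants: 8
Product: 10, kazinol B, (2S)-2-[8-hydroxy-2,2-dimethyl-7-(3-methylbut-2-en-1-yl)-2H-chromen-6-yl]-3,4-dihydro-2H-chromen-7-ol, formed via 9, the 7-hydroxy-2-aryl-1-benzopyrylium (flavylium) (R)-TRIP phosphate, generated in situ and not isolated
Conditions: (R)-TRIP (10 mol%), 5 Å MS, CH2Cl2/PhMe 1:1, 405 nm LED, rt, 1 h; then dark, Hantzsch ester (diethyl 2,6-dimethyl-1,4-dihydropyridine-3,5-dicarboxylate, 2.5 equiv), 0 °C → rt; Et3N quench
Reagents that add atoms: none (the Hantzsch ester delivers only hydrogen; one water is lost)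
Why: Proposed new method: light converts the E-chalcone to the Z-isomer, which closes to the 2H-chromen-2-ol and is dehydrated by the phosphoric acid to the aromatic flavylium/chiral phosphate ion pair 9; the Hantzsch ester adds hydride at C4 to give the achiral 2-aryl-4H-chromene, the acid reprotonates C3 to a 2-aryl chroman-2-ylium/phosphate contact ion pair, and a second hydride delivered within that chiral ion pair sets C2 as S; the closest known reactions are the chiral phosphoric acid/Hantzsch ester cascade reduction of 2-substituted quinolines to tetrahydroquinolines (1,4-hydride, protonation, enantioselective 1,2-hydride), the phosphoric acid-catalysed enantioselective 1,4-reduction of benzopyrylium ions generated from 2H-chromen-2-ols, and phosphoric acid protonation of cyclic enol ethers to oxocarbenium ion pairs; isolated alkenes (prenyl, chromene) are inert to the Hantzsch ester and the acid is too weak to cyclise the o-prenylphenol at rt.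

## Compound list

1 | 1-(3,4-dihydroxyphenyl)ethan-1-one | CC(=O)c1ccc(O)c(O)c1 | starting material
2 | 3-chloro-3-methylbut-1-yne | CC(C)(Cl)C#C | starting material
3 | 1-[3-hydroxy-4-(2-methylbut-3-yn-2-yloxy)phenyl]ethan-1-one | CC(=O)c1ccc(OC(C)(C)C#C)c(O)c1 | intermediate
4 | tert-butyl 2-methylbut-3-en-2-yl carbonate | C=CC(C)(C)OC(=O)OC(C)(C)C | starting material
5 | 1-[3-(2-methylbut-3-en-2-yloxy)-4-(2-methylbut-3-yn-2-yloxy)phenyl]ethan-1-one | CC(=O)c1ccc(OC(C)(C)C#C)c(OC(C)(C)C=C)c1 | intermediate
6 | 1-[8-hydroxy-2,2-dimethyl-7-(3-methylbut-2-en-1-yl)-2H-chromen-6-yl]ethan-1-one | CC(=O)c1cc2C=CC(C)(C)Oc2c(O)c1CC=C(C)C | intermediate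
7 | 2,4-dihydroxybenzaldehyde | O=Cc1ccc(O)cc1O | starting material
8 | (E)-3-(2,4-dihydroxyphenyl)-1-[8-hydroxy-2,2-dimethyl-7-(3-methylbut-2-en-1-yl)-2H-chromen-6-yl]prop-2-en-1-one | CC(C)=CCc1c(C(=O)/C=C/c2ccc(O)cc2O)cc2C=CC(C)(C)Oc2c1O | intermediate
9 | 7-hydroxy-2-[8-hydroxy-2,2-dimethyl-7-(3-methylbut-2-en-1-yl)-2H-chromen-6-yl]chromenylium, (R)-TRIP phosphate salt (cation shown) | CC(C)=CCc1c(-c2ccc3ccc(O)cc3[o+]2)cc2C=CC(C)(C)Oc2c1O | intermediate (in situ)
10 | kazinol B, (2S)-2-[8-hydroxy-2,2-dimethyl-7-(3-methylbut-2-en-1-yl)-2H-chromen-6-yl]-3,4-dihydro-2H-chromen-7-ol | CC(C)=CCc1c([C@@H]2CCc3ccc(O)cc3O2)cc2c(c1O)OC(C)(C)C=C2 | target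

## Summary

Total steps: 5. Longest linear sequence: 5 (fully linear, protecting-group-free).

Steps most likely to fail, with fallbacks:

1. **Step 5.** Three risks:
   - low ee, since the oxocarbenium has no N–H handle for the phosphate;
   - Prins-type capture of the C2 oxocarbenium by the ortho-prenyl alkene to give an indane;
   - acid racemisation of the electron-rich benzylic ether.

   Fallback: abandon the dearomative cascade. Reduce the enone of 8 to the dihydrochalcone (Stryker's reagent), carry out Noyori asymmetric transfer hydrogenation of the aryl ketone to the (R)-carbinol, and close the ring by Mitsunobu reaction on the ortho phenol with inversion to give the 2S flavan.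

2. **Step 4.** The aldehyde is a poor electrophile as its phenoxide, so conversion may be low. Fallback: condense 6 with 2,4-bis(methoxymethoxy)benzaldehyde (made from 7 with MOMCl/i-Pr2NEt) under KOH/EtOH, then remove the MOM groups with dilute HCl/MeOH at rt, conditions that o-prenylphenols are known to tolerate. This gives the same chalcone/flavylium manifold for step 5 at the cost of two extra steps.

3. **Steps 2–3.** The hindered tertiary ether may form as the linear prenyl ether, or the tandem Claisen may give para-migration or loss of isoprene. Fallback: heat 3 alone to the 8-hydroxychromene ketone, O-allylate with allyl bromide, run a simple allyl Claisen to the ortho-allyl phenol, and convert allyl to prenyl by cross-metathesis with 2-methyl-2-butene (Grubbs II); this takes three operations in place of steps 2–3.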